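**Retrosynthetic overview**

1. Ring A is the benzoic acid ring (C-1 CO2H, C-2 OMe, C-3 side chain, C-6 O-aryl) and ring B the aldehyde ring (C-1′ ether O, C-2′ OH, C-4′ Me, C-6′ CHO); no ring is constructed, both start as bought benzenes.
2. Feature used: in ring A the carboxyl-bearing C-1 lies between the methoxy-bearing C-2 and the aryloxy-bearing C-6, which is the pattern left when a nucleophile adds to C-6 and an electrophile to C-1 of a 3-methoxybenzyne.
3. Key disconnection: the C-6–O ether bond and the C-1–CO2H bond, made in one operation from the aryne of silyl triflate 10, the potassium salt of ring-B phenol 17 and CO2 (18); de-allylation and acetal hydrolysis then finish the target.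
4. Silyl triflate 10 from 4-hydroxy-2-methoxybenzaldehyde (1): O-carbamate, Brown methallylboration (sets the (R) benzylic centre), O-methylation, alkene hydrogenation, carbamate-directed silylation between the two oxygens, carbamate cleavage, triflation.
5. Phenol 17 from 2-methoxy-4-methylphenol (11): ortho-formylation, O-demethylation, 3-O-allylation of the catechol dianion, dioxolane formation.

Key step: step 12

**Route**

Step 1
Reactants: 1 4-hydroxy-2-methoxybenzaldehyde
Product: 2 4-formyl-3-methoxyphenyl N,N-diethylcarbamate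
Conditions: Et2NCOCl (1.2 equiv), K2CO3, MeCN, reflux
Reagents that add atoms: N,N-diethylcarbamoyl chloride, CCN(CC)C(=O)Cl
Why: O-acylation of the acidic, unhindered para-formyl phenoxide gives the N,N-diethyl O-aryl carbamate, which protects the phenol through the next steps and later directs the metalation.

Step 2
Reactants: 2 4-formyl-3-methoxyphenyl N,N-diethylcarbamate
Product: 4 4-[(R)-1-hydroxy-3-methylbut-3-en-1-yl]-3-methoxyphenyl N,N-diethylcarbamate, via borinate ester 3 (not isolated)
Conditions: (+)-Ipc2BOMe (1.3 equiv), 2-methylallylmagnesium chloride (1.2 equiv), Et2O, −78 °C → rt; then 2, −78 °C; NaBO3·4H2O, THF–H2O, rt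
Reagents that add atoms: 2-methylallylmagnesium chloride, CC(=C)C[Mg]Cl
Why: Brown asymmetric methallylboration through a closed chair (Zimmerman–Traxler) transition state, in which the B-methallyl reagent bearing the (+)-isopinocampheyl groups [from (−)-α-pinene] should deliver the methallyl group to the Re face of the aryl aldehyde, as this antipode does with benzaldehyde, and so set the (R) carbinol centre, while the diethylcarbamate is not attacked by the borane at −78 °C or by perborate.

Step 3
Reactants: 4 4-[(R)-1-hydroxy-3-methylbut-3-en-1-yl]-3-methoxyphenyl N,N-diethylcarbamate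
Product: 5 3-methoxy-4-[(R)-1-methoxy-3-methylbut-3-en-1-yl]phenyl N,N-diethylcarbamate
Conditions: MeI (3 equiv), NaH (1.3 equiv, added last), THF–DMF, 0 °C → rt
Reagents that add atoms: iodomethane, CI
Why: Williamson etherification at oxygen leaves the configuration at carbon untouched, and adding the base last to the alcohol–MeI mixture traps the alkoxide before it can take the carbamoyl group from the aryl oxygen.

Step 4
Reactants: 5 3-methoxy-4-[(R)-1-methoxy-3-methylbut-3-en-1-yl]phenyl N,N-diethylcarbamate
Product: 6 3-methoxy-4-[(R)-1-methoxy-3-methylbutyl]phenyl N,N-diethylcarbamate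
Conditions: H2 (1 atm), RhCl(PPh3)3 (5 mol %), PhH–EtOH, rt
Reagents that add atoms: none
Why: Homogeneous hydrogenation with Wilkinson's catalyst should saturate the unhindered 1,1-disubstituted alkene without hydrogenolysis of the electron-rich benzylic C–OMe bond, which a heterogeneous palladium catalyst could cleave.

Step 5
Reactants: 6 3-methoxy-4-[(R)-1-methoxy-3-methylbutyl]phenyl N,N-diethylcarbamate
Product: 8 3-methoxy-4-[(R)-1-methoxy-3-methylbutyl]-2-(trimethylsilyl)phenyl N,N-diethylcarbamate, via aryllithium 7 (not isolated)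
Conditions: s-BuLi (1.2 equiv), TMEDA, THF, −78 °C, 1 h; TMSCl, −78 °C → rt
Reagents that add atoms: chlorotrimethylsilane, C[Si](C)(C)Cl
Why: Directed ortho-metalation, in which the O-carbamate and the methoxy group cooperate at the carbon between them (C-2), so that kinetic deprotonation there should outrun the benzylic C–H, and holding the aryllithium at −78 °C until the silyl chloride quench avoids the anionic Fries rearrangement.

Step 6
Reactants: 8 3-methoxy-4-[(R)-1-methoxy-3-methylbutyl]-2-(trimethylsilyl)phenyl N,N-diethylcarbamate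
Product: 9 3-methoxy-4-[(R)-1-methoxy-3-methylbutyl]-2-(trimethylsilyl)phenol
Conditions: Cp2Zr(H)Cl (2.5 equiv), THF, rt; then H2O
Reagents that add atoms: none
Why: Reductive cleavage of an aryl O-carbamate with the Schwartz reagent (hydrozirconation of the carbamate carbonyl, then loss of the aryloxide) runs without acid or base, so the aryl–silicon bond and the benzylic ether should survive.

Step 7
Reactants: 9 3-methoxy-4-[(R)-1-methoxy-3-methylbutyl]-2-(trimethylsilyl)phenol
Product: 10 3-methoxy-4-[(R)-1-methoxy-3-methylbutyl]-2-(trimethylsilyl)phenyl trifluoromethanesulfonate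
Conditions: PhNTf2 (1.3 equiv), DBU (1.5 equiv, added last), MeCN, 0 °C → rt
Reagents that add atoms: N-phenylbis(trifluoromethanesulfonimide), O=S(=O)(N(c1ccccc1)S(=O)(=O)C(F)(F)F)C(F)(F)F
Why: O-sulfonylation of the hindered phenoxide with the mild triflyl donor, with the base added last at 0 °C so that the phenoxide para to the benzylic ether is triflated as it forms and has no time to expel methoxide as a quinone methide.

Step 8
Reactants: 11 2-methoxy-4-methylphenol
Product: 12 2-hydroxy-3-methoxy-5-methylbenzaldehyde
Conditions: hexamethylenetetramine (2 equiv), TFA, 85 °C; then 2 M HCl, rt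
Reagents that add atoms: hexamethylenetetramine, C1N2CN3CN1CN(C2)C3; water, O
Why: Duff formylation, in which the iminium electrophile from hexamethylenetetramine attacks ortho to the free hydroxyl because the para position carries the methyl group, and redox transfer then hydrolysis of the benzylic iminium should give the salicylaldehyde.

Step 9
Reactants: 12 2-hydroxy-3-methoxy-5-methylbenzaldehyde
Product: 14 2,3-dihydroxy-5-methylbenzaldehyde, via cyclic bromoborate 13 (not isolated)
Conditions: BBr3 (2.5 equiv), CH2Cl2, −78 °C → rt; then H2O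
Reagents that add atoms: none
Why: Lewis-acid cleavage of the aryl methyl ether (bromide attacks the O-methyl group of the boron-bound ether), with the catechol held as its cyclic borate until aqueous hydrolysis, a standard demethylation of 3-methoxysalicylaldehydes.

Step 10
Reactants: 14 2,3-dihydroxy-5-methylbenzaldehyde
Product: 16 3-(allyloxy)-2-hydroxy-5-methylbenzaldehyde, via disodium catecholate 15 (not isolated)
Conditions: NaH (2.2 equiv), DMSO, rt; allyl bromide (1.0 equiv), rt; 1 M HCl
Reagents that add atoms: allyl bromide, C=CCBr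
Why: Regioselective SN2 alkylation of the catechol dianion, in which the 2-phenoxide is conjugated with and chelated to the formyl group, so the more nucleophilic 3-phenoxide should take the single equivalent of allyl bromide.

Step 11
Reactants: 16 3-(allyloxy)-2-hydroxy-5-methylbenzaldehyde
Product: 17 2-(allyloxy)-6-(1,3-dioxolan-2-yl)-4-methylphenol
Conditions: HOCH2CH2OH (5 equiv), p-TsOH·H2O (cat.), PhMe, reflux, Dean–Stark; Et3N quench
Reagents that add atoms: ethylene glycol, OCCO
Why: Acid-catalysed acetalization driven by azeotropic removal of water, which tolerates the free phenol and stays well below the temperature of an aromatic Claisen rearrangement of the allyl ether.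

Step 12
Reactants: 10 3-methoxy-4-[(R)-1-methoxy-3-methylbutyl]-2-(trimethylsilyl)phenyl trifluoromethanesulfonate; 17 2-(allyloxy)-6-(1,3-dioxolan-2-yl)-4-methylphenol; 18 carbon dioxide
Product: 22 6-[2-(allyloxy)-6-(1,3-dioxolan-2-yl)-4-methylphenoxy]-2-methoxy-3-[(R)-1-methoxy-3-methylbutyl]benzoic acid, via potassium phenoxide 19 (not isolated), via aryne 20 (not isolated), via aryl anion 21 (not isolated)
Conditions: 17 (1.5 equiv), KH (1.5 equiv), THF, 0 °C; 18-crown-6 (3 equiv), KF (3 equiv), CO2 (1 atm); 10 (1.0 equiv) in THF added over 4 h, 0 °C → rt; NaHCO3 extraction, then pH 4–5 (NaH2PO4), 0 °C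
Reagents that add atoms: carbon dioxide, O=C=O
Why: Proposed new method: fluoride attacks the silicon of 10 and triflate leaves to give the 3-methoxy-4-alkylbenzyne 20, the inductively withdrawing methoxy group makes C-6 the more electrophilic aryne carbon, so the crown-ether-separated phenoxide 19 adds there and the charge develops at C-1 beside the methoxy oxygen, and the resulting aryl anion 21 adds to CO2 to give the carboxylate of 22. The closest known reaction type is the fluoride-triggered three-component coupling of arynes with neutral nitrogen nucleophiles and CO2 under KF/18-crown-6 in THF, together with the fluoride-mediated O-arylation of phenols by ortho-silylaryl triflates, and the untested part is carboxylative trapping after addition of an anionic, 2,6-disubstituted phenoxide. No ring is closed and no stereocentre is formed, and the benzylic stereocentre of 10 is remote from the reacting carbons and is not touched. Two selectivities are needed: attack at C-6 over C-1, secured by the methoxy group next to the triple bond, and carboxylation over protonation of 21, secured by the phenoxide preformed with KH (hydrogen is the only co-product), by THF in place of a C–H acidic solvent and by a CO2-saturated solution. The dioxolane prevents 21 from closing onto a ring-B carbonyl to a xanthenol, and slow addition of 10 keeps the aryne concentration low so that the product carboxylate and the reversibly formed aryl carbonate of 19 should not compete as nucleophiles.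

Step 13
Reactants: 22 6-[2-(allyloxy)-6-(1,3-dioxolan-2-yl)-4-methylphenoxy]-2-methoxy-3-[(R)-1-methoxy-3-methylbutyl]benzoic acid
Product: 23 6-[2-(1,3-dioxolan-2-yl)-6-hydroxy-4-methylphenoxy]-2-methoxy-3-[(R)-1-methoxy-3-methylbutyl]benzoic acid
Conditions: Pd(PPh3)4 (5 mol %), morpholine (5 equiv), THF, rt; pH 5 buffer
Reagents that add atoms: none
Why: Tsuji–Trost de-allylation, in which palladium(0) ionizes the aryl allyl ether to a π-allyl complex and the phenoxide, morpholine takes up the allyl group, and the carboxylic acid, the acetal and the benzylic ether are not affected.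

Step 14
Reactants: 23 6-[2-(1,3-dioxolan-2-yl)-6-hydroxy-4-methylphenoxy]-2-methoxy-3-[(R)-1-methoxy-3-methylbutyl]benzoic acid
Product: 24 6-(2-formyl-6-hydroxy-4-methylphenoxy)-2-methoxy-3-[(R)-1-methoxy-3-methylbutyl]benzoic acid (CNP0328949.1)
Conditions: 1 M HCl, THF, rt
Reagents that add atoms: water, O
Why: Acid-catalysed hydrolysis of the aryl dioxolane through an aryl-stabilized oxocarbenium ion is fast in dilute acid at room temperature, conditions too weak to ionize the benzylic methyl ether, so the (R) centre should be retained.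

**Compound list**

1 | 4-hydroxy-2-methoxybenzaldehyde | COc1cc(O)ccc1C=O | starting material
2 | 4-formyl-3-methoxyphenyl N,N-diethylcarbamate | COc1cc(OC(=O)N(CC)CC)ccc1C=O | intermediate
3 | (R)-1-[4-(diethylcarbamoyloxy)-2-methoxyphenyl]-3-methylbut-3-en-1-yl bis[(1S,2R,3S,5S)-isopinocampheyl]borinate (not isolated) | COc1cc(OC(=O)N(CC)CC)ccc1[C@@H](CC(C)=C)OB([C@H]1C[C@H]2C[C@@H]([C@@H]1C)C2(C)C)[C@H]1C[C@H]2C[C@@H]([C@@H]1C)C2(C)C | intermediate
4 | 4-[(R)-1-hydroxy-3-methylbut-3-en-1-yl]-3-methoxyphenyl N,N-diethylcarbamate | COc1cc(OC(=O)N(CC)CC)ccc1[C@@H](CC(C)=C)O | intermediate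
5 | 3-methoxy-4-[(R)-1-methoxy-3-methylbut-3-en-1-yl]phenyl N,N-diethylcarbamate | COc1cc(OC(=O)N(CC)CC)ccc1[C@@H](CC(C)=C)OC | intermediate
6 | 3-methoxy-4-[(R)-1-methoxy-3-methylbutyl]phenyl N,N-diethylcarbamate | COc1cc(OC(=O)N(CC)CC)ccc1[C@@H](CC(C)C)OC | intermediate
7 | 2-lithio-3-methoxy-4-[(R)-1-methoxy-3-methylbutyl]phenyl N,N-diethylcarbamate (not isolated) | COc1c([Li])c(OC(=O)N(CC)CC)ccc1[C@@H](CC(C)C)OC | intermediate
8 | 3-methoxy-4-[(R)-1-methoxy-3-methylbutyl]-2-(trimethylsilyl)phenyl N,N-diethylcarbamate | COc1c([Si](C)(C)C)c(OC(=O)N(CC)CC)ccc1[C@@H](CC(C)C)OC | intermediate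
9 | 3-methoxy-4-[(R)-1-methoxy-3-methylbutyl]-2-(trimethylsilyl)phenol | COc1c([Si](C)(C)C)c(O)ccc1[C@@H](CC(C)C)OC | intermediate
10 | 3-methoxy-4-[(R)-1-methoxy-3-methylbutyl]-2-(trimethylsilyl)phenyl trifluoromethanesulfonate | COc1c([C@@H](CC(C)C)OC)ccc(OS(=O)(=O)C(F)(F)F)c1[Si](C)(C)C | intermediate
11 | 2-methoxy-4-methylphenol | COc1cc(C)ccc1O | starting material
12 | 2-hydroxy-3-methoxy-5-methylbenzaldehyde | COc1cc(C)cc(C=O)c1O | intermediate
13 | 2-bromo-6-methyl-1,3,2-benzodioxaborole-4-carbaldehyde (not isolated) | Cc1cc(C=O)c2OB(Br)Oc2c1 | intermediate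
14 | 2,3-dihydroxy-5-methylbenzaldehyde | Cc1cc(O)c(O)c(C=O)c1 | intermediate
15 | disodium 3-formyl-5-methylbenzene-1,2-diolate (not isolated) | [Na+].[Na+].[O-]c1cc(C)cc(C=O)c1[O-] | intermediate
16 | 3-(allyloxy)-2-hydroxy-5-methylbenzaldehyde | C=CCOc1cc(C)cc(C=O)c1O | intermediate
17 | 2-(allyloxy)-6-(1,3-dioxolan-2-yl)-4-methylphenol | Oc1c(OCC=C)cc(C)cc1C1OCCO1 | intermediate
18 | carbon dioxide | O=C=O | starting material
19 | potassium 2-(allyloxy)-6-(1,3-dioxolan-2-yl)-4-methylphenolate (not isolated) | [K+].[O-]c1c(OCC=C)cc(C)cc1C1OCCO1 | intermediate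
20 | 3-methoxy-4-[(R)-1-methoxy-3-methylbutyl]benzyne (not isolated) | COC1=C([C@@H](CC(C)C)OC)C=CC#C1 | intermediate
21 | potassium 6-[2-(allyloxy)-6-(1,3-dioxolan-2-yl)-4-methylphenoxy]-2-methoxy-3-[(R)-1-methoxy-3-methylbutyl]benzen-1-ide (not isolated) | COc1c([C@@H](CC(C)C)OC)ccc(Oc2c(OCC=C)cc(C)cc2C2OCCO2)[c-]1.[K+] | intermediate
22 | 6-[2-(allyloxy)-6-(1,3-dioxolan-2-yl)-4-methylphenoxy]-2-methoxy-3-[(R)-1-methoxy-3-methylbutyl]benzoic acid | COc1c([C@@H](CC(C)C)OC)ccc(Oc2c(OCC=C)cc(C)cc2C2OCCO2)c1C(=O)O | intermediate
23 | 6-[2-(1,3-dioxolan-2-yl)-6-hydroxy-4-methylphenoxy]-2-methoxy-3-[(R)-1-methoxy-3-methylbutyl]benzoic acid | COc1c([C@@H](CC(C)C)OC)ccc(Oc2c(O)cc(C)cc2C2OCCO2)c1C(=O)O | intermediate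
24 | 6-(2-formyl-6-hydroxy-4-methylphenoxy)-2-methoxy-3-[(R)-1-methoxy-3-methylbutyl]benzoic acid | COc1c([C@@H](CC(C)C)OC)ccc(Oc2c(O)cc(C)cc2C=O)c1C(=O)O | target

**Step count and risks**

Total step count: 14 (steps 1–7 to the silyl triflate, steps 8–11 to the phenol, steps 12–14 from the coupling to the target).
Longest linear sequence: 10 steps (1–7, then 12–14).

Steps most likely to fail:

1. Step 12 (the step marked as a proposed new method). The aryl anion may be protonated before it meets CO2. The phenoxide may also be held back as its carbonate, so that the aryne is used up by fluoride or by the product carboxylate. Fallback by known reactions, setting out from 10 and 17: the two are combined with CsF in MeCN at rt without CO2 (aryne O-arylation with proton capture, same regiochemistry) to give 2-[3-(allyloxy)-2-{3-methoxy-4-[(R)-1-methoxy-3-methylbutyl]phenoxy}-5-methylphenyl]-1,3-dioxolane F1. The allyl group is removed with Pd(PPh3)4/morpholine to give 3-(1,3-dioxolan-2-yl)-2-{3-methoxy-4-[(R)-1-methoxy-3-methylbutyl]phenoxy}-5-methylphenol F2. Treatment of F2 with n-BuLi/TMEDA (2.5 equiv) in THF at −78 → 0 °C should first deprotonate the phenol and then lithiate ring A at C-1 between the methoxy and aryloxy oxygens (directed ortho-metalation of a resorcinol-type diether), giving the dilithio species F3. Quenching F3 with CO2 and mild acidification gives 23, where the route is rejoined before step 14.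

2. Step 6. Hydride delivery to a carbamate carbonyl shielded by the neighbouring trimethylsilyl group may be slow, and prolonged exposure may start protodesilylation. Fallback, setting out from 6: the unhindered carbamate is cleaved first with Cp2Zr(H)Cl to 3-methoxy-4-[(R)-1-methoxy-3-methylbutyl]phenol F4, which is converted with isopropyl isocyanate/Et3N into 3-methoxy-4-[(R)-1-methoxy-3-methylbutyl]phenyl N-isopropylcarbamate F5. In one flask F5 is N-silylated with TMSOTf/TMEDA to the N-(trimethylsilyl) carbamate F6, lithiated with n-BuLi/TMEDA at −78 °C to the aryllithium F7, and quenched with TMSCl to the N,2-bis(trimethylsilyl) compound F8. Acidic work-up gives 3-methoxy-4-[(R)-1-methoxy-3-methylbutyl]-2-(trimethylsilyl)phenyl N-isopropylcarbamate F9. This secondary carbamate is cleaved by base through an isocyanate (DBU, Et2NH, MeCN, 40 °C), not by hydride, giving phenol 9 in the flask, and PhNTf2 then gives 10.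

3. Step 2. Facial selectivity on the electron-rich, ortho-substituted aldehyde may be insufficient, and since no later step adds a stereocentre the minor enantiomer could not be removed as a diastereomer. Fallback, setting out from 2: isobutylmagnesium bromide (THF, −78 °C) gives racemic 4-(1-hydroxy-3-methylbutyl)-3-methoxyphenyl N,N-diethylcarbamate F10. Dess–Martin oxidation gives 3-methoxy-4-(3-methylbutanoyl)phenyl N,N-diethylcarbamate F11. Corey–Bakshi–Shibata reduction with the (S)-oxazaborolidine and BH3·SMe2 should give 4-[(R)-1-hydroxy-3-methylbutyl]-3-methoxyphenyl N,N-diethylcarbamate F12, with the aryl group as the large substituent as in the reduction of acetophenone to the (R) alcohol. Methylation with NaH/MeI returns to 6, bypassing steps 2–4.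

**Further compounds**

F1 | step 12 | 2-[3-(allyloxy)-2-{3-methoxy-4-[(R)-1-methoxy-3-methylbutyl]phenoxy}-5-methylphenyl]-1,3-dioxolane | COc1cc(Oc2c(OCC=C)cc(C)cc2C2OCCO2)ccc1[C@@H](CC(C)C)OC
F2 | step 12 | 3-(1,3-dioxolan-2-yl)-2-{3-methoxy-4-[(R)-1-methoxy-3-methylbutyl]phenoxy}-5-methylphenol | COc1cc(Oc2c(O)cc(C)cc2C2OCCO2)ccc1[C@@H](CC(C)C)OC
F3 | step 12 | lithium 3-(1,3-dioxolan-2-yl)-2-{2-lithio-3-methoxy-4-[(R)-1-methoxy-3-methylbutyl]phenoxy}-5-methylphenolate | COc1c([Li])c(Oc2c(O[Li])cc(C)cc2C2OCCO2)ccc1[C@@H](CC(C)C)OC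
F4 | step 6 | 3-methoxy-4-[(R)-1-methoxy-3-methylbutyl]phenol | COc1cc(O)ccc1[C@@H](CC(C)C)OC
F5 | step 6 | 3-methoxy-4-[(R)-1-methoxy-3-methylbutyl]phenyl N-isopropylcarbamate | COc1cc(OC(=O)NC(C)C)ccc1[C@@H](CC(C)C)OC
F6 | step 6 | 3-methoxy-4-[(R)-1-methoxy-3-methylbutyl]phenyl N-isopropyl-N-(trimethylsilyl)carbamate | COc1cc(OC(=O)N(C(C)C)[Si](C)(C)C)ccc1[C@@H](CC(C)C)OC
F7 | step 6 | 2-lithio-3-methoxy-4-[(R)-1-methoxy-3-methylbutyl]phenyl N-isopropyl-N-(trimethylsilyl)carbamate | COc1c([Li])c(OC(=O)N(C(C)C)[Si](C)(C)C)ccc1[C@@H](CC(C)C)OC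
F8 | step 6 | 3-methoxy-4-[(R)-1-methoxy-3-methylbutyl]-2-(trimethylsilyl)phenyl N-isopropyl-N-(trimethylsilyl)carbamate | COc1c([Si](C)(C)C)c(OC(=O)N(C(C)C)[Si](C)(C)C)ccc1[C@@H](CC(C)C)OC
F9 | step 6 | 3-methoxy-4-[(R)-1-methoxy-3-methylbutyl]-2-(trimethylsilyl)phenyl N-isopropylcarbamate | COc1c([Si](C)(C)C)c(OC(=O)NC(C)C)ccc1[C@@H](CC(C)C)OC
F10 | step 2 | 4-(1-hydroxy-3-methylbutyl)-3-methoxyphenyl N,N-diethylcarbamate (racemic) | COc1cc(OC(=O)N(CC)CC)ccc1C(O)CC(C)C
F11 | step 2 | 3-methoxy-4-(3-methylbutanoyl)phenyl N,N-diethylcarbamate | COc1cc(OC(=O)N(CC)CC)ccc1C(=O)CC(C)C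
F12 | step 2 | 4-[(R)-1-hydroxy-3-methylbutyl]-3-methoxyphenyl N,N-diethylcarbamate | COc1cc(OC(=O)N(CC)CC)ccc1[C@@H](CC(C)C)O
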